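Locants used throughout: butenolide O1, C2(=O), C3(CH3), C4(H), C5; side chain from C5: C1'(=CH), C2'(stereocentre, CH3), C3'(H2), C4'=C5', C6'(CH3)=C7', C8'(H2), C9'(H2). C9' is bound to C4 of the central furan, whose C2 carries the furan-3-ylmethyl group.

## The problem

The target is a C25 chain with three five-membered oxygen rings: a 3-substituted furan, joined through one CH2 to C2 of a 2,4-disubstituted furan, whose C4 bears a nine-carbon chain ending in a 3-methyl-5-ylidenefuran-2(5H)-one. The hardest element is the exocyclic enol-lactone double bond C5=C1'. It is E (C2' cis to H-4, trans to O1), which is the less stable geometry and the opposite of what alkyne lactonisation with proton delivery, enol-lactonisation of a keto acid or aldol/dehydration normally give. The only stereocentre, C2' (S), sits directly on that alkene and has no neighbour that could relay configuration to it. Its hydrogen is vinylogously acidic (ε to the lactone carbonyl), so strong base threatens the centre, and iodine, thiyl radicals, light or strong acid can equilibrate C5=C1' to Z. The chain also holds a (4'E,6'E)-diene whose trisubstituted half needs the methyl on C6', not C7'. Both furans are acid- and oxidant-sensitive, and the 2,4-pattern of the central one is not reached by simple metalation of a 3-alkylfuran. The feature that opens a short route is the array O1–C5(=C1'H)–C2'H(CH3)–C3'H2–C4'H=. O1 and C2' lie anti across C5=C1', exactly as a carboxylate oxygen and a carbon group are placed when they add anti across a terminal alkyne C5≡C1'; and C2' is β to C4', an sp2 carbon that can be carried as an aldehyde, so C2'–C3'–C4' with its methyl is a crotonaldehyde unit.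

## Retrosynthesis

**C5'–C6' (19 ⇒ 7 + 18).** The diene is cut at its central single bond into alkenylboronate 7 and alkenyl iodide 18. A C4'=C5' olefination would expose the enol lactone and H-2' to a basic ylide or sulfone anion with uncertain E/Z control, and a C7'–C8' sp2–sp3 cut is less convergent. This cut joins two halves of similar size in which every double bond is already fixed, by a coupling that retains both geometries. It asks only for a mild base and exclusion of light.

**C4'=C5' (7 ⇒ 6).** The boron-bearing alkene is traced to aldehyde 6 by a one-carbon chromium(II) borylolefination. The neighbouring option, an alkyne at C4' followed by hydroboration, would need a basic homologation. Aldehyde 6 is β-branched, so C2' cannot epimerise through an enol. The reaction must be E-selective and non-basic.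

**O1–C5, C1'–C2' and C3'–H (6 ⇒ 4 + 5), the key cut.** Three bonds are cut at once: the lactone C–O bond, the bond from the exocyclic carbon to the stereocentre, and a C–H bond α to the aldehyde. This leads back to the achiral enynoic acid 4 and crotonaldehyde 5. Olefination at C5=C1' or coupling at C4–C5 would each leave either the E geometry or the stereocentre unsolved. Here the E geometry follows from anti addition across the alkyne, and the stereocentre is created in the same event. The precursors are a C6 acid and a C4 commodity enal; the product has the ring, the E alkene, the stereocentre and the handle for the diene. The forward reaction must close 5-exo, insert the enal face-selectively and end by protonolysis.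

**C2=C3 (4 ⇒ 3 ⇒ 1 + 2).** The Z-trisubstituted alkene of 4 is cut by olefination into silyl propynal 1 and phosphonate 2; ester and silyl group of 3 fall in one hydrolysis. A Z-selective olefination is required, because only the Z acid can lactonise.

**C6'–I and C7'–H (18 ⇒ 16).** The iodoalkene is the syn-hydrometalation/iodination product of the 2-alkyne 16. This is chosen over Wittig routes to the trisubstituted alkene, which need several redox steps. The metal must settle on the methyl-bearing carbon.

**C4(furan)–C9' (16 ⇒ 12 + 15; 15 from 14; 14 from 13).** The sp2–sp3 bond is cut into bromofuran 12 and the alkylzinc 15, made from iodide 14 and thus from pent-3-yn-1-ol 13. Alkylation of a 3-furyllithium would be slow and risks migration of lithium to the α-position.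

**CH2 bridge (12 ⇒ 11 ⇒ 9 + 10; 10 from 8).** The bis-furylmethane is cut at the CH2–C3 bond of the terminal furan. Furan-3-yllithium 10 (from 3-bromofuran 8) adds to aldehyde 9, which already carries the 2,4-pattern, and carbinol 11 is deoxygenated. The deoxygenation must spare two acid-sensitive furans.

## Roads not taken

Alternative 1: The most obvious plan cuts O1–C5 and C4–C5 and builds the butenolide last, from (2Z)-3-iodo-2-methylprop-2-enoic acid A1 and the full-length chiral alkyne A2. The forward key step is a Sonogashira coupling followed in the same flask by 5-exo-dig anti addition of the carboxylate oxygen and a proton across the internal alkyne. Because the proton, not the chain, enters trans to oxygen, this gives the 5Z isomer A3. A3 is also the thermodynamic isomer, so equilibration cannot correct it. A2 would need its stereocentre from a stoichiometric auxiliary or the chiral pool in a long linear sequence. The chosen plan uses the same anti addition but lets the chain carbon take the position trans to oxygen.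

Alternative 2: Cut C5=C1' as an aldol/dehydration. Vinylogous Mukaiyama aldol addition of silyloxyfuran A4 to the α-methyl aldehyde A5 would give hydroxyalkyl butenolide A6, and a stereospecific anti elimination of the activated hydroxyl would give 19. The E alkene needs the unlike arrangement of the two temporary centres (5R,1'S, as drawn for A6). This must be won against the facial bias of an α-branched, epimerisable aldehyde, and any E1cB component through the aromatic furanolate leaks to the Z isomer. Two stereocentres are made only to be destroyed, and A5 again costs a long linear sequence. In the chosen key step the geometry is a consequence of mechanism, not of a diastereomer ratio.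

Alternative 3: Cut C1'–C2' by sp2–sp3 cross-coupling. Iodolactonisation of 4 would give the (E)-iodomethylidene butenolide A7 (iodine anti to O1), to be joined with retention to the configurationally defined secondary alkylzinc A8. The geometry is secure. However, the stereocentre must come stoichiometrically from the chiral pool through an inversion and an iodine–lithium exchange at very low temperature, in the presence of a diene and two furans with acidic α-hydrogens, and the organometallic carries most of the molecule into its riskiest step. The chosen cascade forms the same C1'–C2' bond together with the lactone, catalytically, from achiral C6 and C4 components. A shortened form of this alternative is kept as the fallback for step 3.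

Key step: step 3

Remark (assumption): the SMILES is read as 5E (C2' cis to H-4), 2'S, 4'E, 6'E; all compounds containing the enol lactone are handled in the dark and kept from iodine, thiols and strong base.

Remark (assumption): the sense of induction in step 3 cannot be predicted with confidence for this new substrate pair; one calibration run settles which antipode of the ligand is used.

## Route

Step 1  
Reactants: 1 3-(trimethylsilyl)prop-2-ynal; 2 ethyl 2-[bis(2,2,2-trifluoroethoxy)phosphoryl]propanoate  
Product: 3 ethyl (2Z)-2-methyl-5-(trimethylsilyl)pent-2-en-4-ynoate  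
Conditions: KHMDS, 18-crown-6, THF, −78 °C  
Reagents that add atoms: none  
Why: Still–Gennari variant of the Horner–Wadsworth–Emmons reaction: the bis(trifluoroethyl) phosphonate makes elimination from the first-formed adduct fast, so the kinetic Z-trisubstituted enoate should result, with the ester cis to the alkyne as the later lactonisation demands. No stereocentre is formed.

Step 2  
Reactants: 3 ethyl (2Z)-2-methyl-5-(trimethylsilyl)pent-2-en-4-ynoate  
Product: 4 (2Z)-2-methylpent-2-en-4-ynoic acid  
Conditions: LiOH·H2O, THF/H2O, 0 → 25 °C; then 1 M HCl to pH 3  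
Reagents that add atoms: lithium hydroxide, [Li+].[OH-]  
Why: Saponification of the ester and hydroxide-induced cleavage of the alkynyl–silicon bond occur in one operation; the carboxylate is not a Michael acceptor, so the Z alkene is not at risk.

Step 3  
Reactants: 4 (2Z)-2-methylpent-2-en-4-ynoic acid; 5 (2E)-but-2-enal  
Product: 6 (3S,4E)-3-methyl-4-(4-methyl-5-oxofuran-2(5H)-ylidene)butanal  
Conditions: [Pd(chiraphos)(PhCN)2](SbF6)2 (5 mol %; ligand enantiomer chosen for the 3S configuration of 6), 5 (5 equiv), acetone/H2O (20:1), 0 → 25 °C, dark  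
Reagents that add atoms: none  
Why: Proposed new method: the dicationic Pd(II) centre binds the terminal alkyne of 4 and the carboxylate oxygen attacks the internal alkyne carbon from the face opposite to palladium (anti-oxypalladation), which closes the butenolide and leaves palladium on C1' trans to O1; the alkenyl–Pd bond then adds syn across the C=C bond of 5 (C1' to the β-carbon, Pd to the α-carbon) and the palladium enolate is protonated by the acid released in the first event, which returns Pd(II). The closest known reaction types are the Pd(II)-catalysed nucleopalladation of alkynes followed by conjugate addition to acrolein or vinyl ketones, and the chiral-diphosphine Pd(II)-catalysed 1,4-addition of organoboron reagents to acyclic enones and enals, in which the same insertion and enolate protonolysis set a β-stereocentre; new is their union in an intermolecular, enantioselective form with a β-methyl enal. The ring closed is the five-membered lactone, by 5-exo-dig O-attack, which for a terminal alkyne is also the Markovnikov mode and should beat 6-endo closure to the pyranone. The exocyclic double bond is E by mechanism, because the new carbon takes the place of palladium with retention and palladium stood anti to oxygen. The C2' stereocentre arises in the insertion step and is controlled by the C2-symmetric diphosphine, which differentiates the enantiofaces of the enal bound cis to the alkenyl ligand. The step needs insertion to outrun protonolysis of the alkenyl–Pd bond (excess 5, unhindered terminal alkenyl–Pd carbon, non-coordinating anion) and enolate protonolysis to outrun β-hydride elimination (the cis-chelating diphosphine leaves no free site, and water and acid are present).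

Step 4  
Reactants: 6 (3S,4E)-3-methyl-4-(4-methyl-5-oxofuran-2(5H)-ylidene)butanal  
Product: 7 (5E)-3-methyl-5-[(2S,4E)-2-methyl-5-(4,4,5,5-tetramethyl-1,3,2-dioxaborolan-2-yl)pent-4-en-1-ylidene]furan-2(5H)-one  
Conditions: Cl2CHBpin, CrCl2, LiI, THF, 25 °C, dark  
Reagents that add atoms: 2-(dichloromethyl)-4,4,5,5-tetramethyl-1,3,2-dioxaborolane, ClC(Cl)B1OC(C)(C)C(C)(C)O1  
Why: Takai–Utimoto borylolefination: the geminal dichromium species adds to the aldehyde and eliminates to the E alkenylboronate; such chromium(II) reagents are not basic and do not attack esters or lactones. C2' is β to the carbonyl and cannot epimerise.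

Step 5  
Reactants: 8 3-bromofuran; 9 4-bromofuran-2-carbaldehyde  
Product: 11 (4-bromofuran-2-yl)(furan-3-yl)methanol, via furan-3-yllithium 10 (not isolated)  
Conditions: n-BuLi, THF, −78 °C; then 9, −78 °C; aq. NH4Cl  
Reagents that add atoms: none  
Why: Bromine–lithium exchange gives 10, which stays on C3 at −78 °C, and 1,2-addition to the aldehyde of 9 is much faster than exchange with its ring bromine. The 2,4-pattern of the central furan is thus taken from commercial 9; the carbinol centre is racemic and is removed in step 6.

Step 6  
Reactants: 11 (4-bromofuran-2-yl)(furan-3-yl)methanol  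
Product: 12 4-bromo-2-(furan-3-ylmethyl)furan  
Conditions: Et3SiH, CF3CO2H, CH2Cl2, −40 → 0 °C  
Reagents that add atoms: none  
Why: Ionic hydrogenation: the carbinol ionises to a cation stabilised by both furan rings and is reduced by hydride transfer from the silane; low temperature and excess silane are meant to outrun Friedel–Crafts capture by a furan.

Step 7  
Reactants: 13 pent-3-yn-1-ol  
Product: 14 5-iodopent-2-yne  
Conditions: I2, PPh3, imidazole, CH2Cl2, 0 → 25 °C  
Reagents that add atoms: iodine, II  
Why: Appel-type iodination through the alkoxyphosphonium salt (SN2 at a primary carbon); the internal alkyne is inert.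

Step 8  
Reactants: 14 5-iodopent-2-yne; 12 4-bromo-2-(furan-3-ylmethyl)furan  
Product: 16 2-(furan-3-ylmethyl)-4-(pent-3-yn-1-yl)furan, via iodo(pent-3-yn-1-yl)zinc 15 (not isolated)  
Conditions: Zn dust (activated with BrCH2CH2Br, Me3SiCl), LiCl, THF, 40 °C; then 12, Pd(OAc)2 (2 mol %), SPhos (4 mol %), THF, 25 → 50 °C  
Reagents that add atoms: none  
Why: Direct zinc insertion into the primary iodide, then Negishi sp3–sp2 coupling with the heteroaryl bromide; the bulky biarylphosphine favours reductive elimination over β-hydride elimination, and the organozinc tolerates the furans and the internal alkyne.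

Step 9  
Reactants: 16 2-(furan-3-ylmethyl)-4-(pent-3-yn-1-yl)furan  
Product: 18 2-(furan-3-ylmethyl)-4-[(3E)-4-iodopent-3-en-1-yl]furan, via the alkenylzirconocene chloride 17 (not isolated)  
Conditions: Cp2Zr(H)Cl (2 equiv), THF, 25 → 45 °C, dark; then I2, THF, −78 °C  
Reagents that add atoms: iodine, II  
Why: syn-Hydrozirconation of the internal alkyne; with excess zirconium hydride the regioisomeric alkenylzirconiums equilibrate toward metal on the less hindered, methyl-bearing carbon. Iodinolysis proceeds with retention, so iodine ends on C6' trans to the CH2 chain (E).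

Step 10  
Reactants: 7 (5E)-3-methyl-5-[(2S,4E)-2-methyl-5-(4,4,5,5-tetramethyl-1,3,2-dioxaborolan-2-yl)pent-4-en-1-ylidene]furan-2(5H)-one; 18 2-(furan-3-ylmethyl)-4-[(3E)-4-iodopent-3-en-1-yl]furan  
Product: 19 (5E)-5-[(2S,4E,6E)-9-[5-(furan-3-ylmethyl)furan-3-yl]-2,6-dimethylnona-4,6-dien-1-ylidene]-3-methylfuran-2(5H)-one  
Conditions: Pd(OAc)2 (5 mol %), SPhos (10 mol %), aq. K3PO4 (2 equiv), THF, 25 °C, dark  
Reagents that add atoms: none  
Why: Suzuki–Miyaura alkenyl–alkenyl coupling; oxidative addition and transmetalation both retain alkene geometry, so the (4'E,6'E)-diene follows from 7 and 18. Aqueous phosphate at room temperature is the mildest base that still activates the pinacol boronate, chosen to spare the enol lactone and H-2'.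

## Compound list

1 | 3-(trimethylsilyl)prop-2-ynal | C[Si](C)(C)C#CC=O | starting material  
2 | ethyl 2-[bis(2,2,2-trifluoroethoxy)phosphoryl]propanoate | CCOC(=O)C(C)P(=O)(OCC(F)(F)F)OCC(F)(F)F | starting material  
3 | ethyl (2Z)-2-methyl-5-(trimethylsilyl)pent-2-en-4-ynoate | CCOC(=O)/C(C)=C\C#C[Si](C)(C)C | intermediate  
4 | (2Z)-2-methylpent-2-en-4-ynoic acid | C#C/C=C(C)\C(O)=O | intermediate  
5 | (2E)-but-2-enal (crotonaldehyde) | C/C=C/C=O | starting material  
6 | (3S,4E)-3-methyl-4-(4-methyl-5-oxofuran-2(5H)-ylidene)butanal | CC1=C/C(=C\[C@@H](C)CC=O)OC1=O | intermediate  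
7 | (5E)-3-methyl-5-[(2S,4E)-2-methyl-5-(4,4,5,5-tetramethyl-1,3,2-dioxaborolan-2-yl)pent-4-en-1-ylidene]furan-2(5H)-one | CC1=C/C(=C\[C@@H](C)C/C=C/B2OC(C)(C)C(C)(C)O2)OC1=O | intermediate  
8 | 3-bromofuran | Brc1ccoc1 | starting material  
9 | 4-bromofuran-2-carbaldehyde | O=Cc1cc(Br)co1 | starting material  
10 | furan-3-yllithium | [Li]c1ccoc1 | intermediate (not isolated)  
11 | (4-bromofuran-2-yl)(furan-3-yl)methanol (racemic) | OC(c1ccoc1)c1cc(Br)co1 | intermediate  
12 | 4-bromo-2-(furan-3-ylmethyl)furan | Brc1coc(Cc2ccoc2)c1 | intermediate  
13 | pent-3-yn-1-ol | CC#CCCO | starting material  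
14 | 5-iodopent-2-yne | CC#CCCI | intermediate  
15 | iodo(pent-3-yn-1-yl)zinc | CC#CCC[Zn]I | intermediate (not isolated)  
16 | 2-(furan-3-ylmethyl)-4-(pent-3-yn-1-yl)furan | CC#CCCc1coc(Cc2ccoc2)c1 | intermediate  
17 | chloridobis(cyclopentadienyl){(2E)-5-[5-(furan-3-ylmethyl)furan-3-yl]pent-2-en-2-yl}zirconium | C/C(=C\CCc1coc(Cc2ccoc2)c1)[Zr](Cl)(C1C=CC=C1)C1C=CC=C1 | intermediate (not isolated)  
18 | 2-(furan-3-ylmethyl)-4-[(3E)-4-iodopent-3-en-1-yl]furan | C/C(I)=C\CCc1coc(Cc2ccoc2)c1 | intermediate  
19 | (5E)-5-[(2S,4E,6E)-9-[5-(furan-3-ylmethyl)furan-3-yl]-2,6-dimethylnona-4,6-dien-1-ylidene]-3-methylfuran-2(5H)-one | CC1=C/C(=C\[C@@H](C)C/C=C/C(C)=C/CCc2coc(Cc3ccoc3)c2)OC1=O | target  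

## Step count and risks

Total steps: 10. Longest linear sequence: 5 steps (steps 1, 2, 3, 4, 10; equally steps 5, 6, 8, 9, 10).

**Step 3 (key step, Proposed new method).** The most likely failure is protonolysis of the alkenyl–palladium bond before the β-substituted enal inserts, which would give plain cycloisomerisation. Poor enantioface discrimination on an acyclic enal, or acid-promoted equilibration of the kinetic E enol lactone to Z, could erode the stereochemical result. Fallback by known chemistry, setting out from 4 and returning at 6:
- Iodolactonisation of 4 (I2, NaHCO3, MeCN; anti addition, iodine trans to O1) gives (5E)-5-(iodomethylidene)-3-methylfuran-2(5H)-one F1.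
- In parallel, commercial (3R)-butane-1,3-diol F2 is silylated at the primary hydroxyl to (2R)-4-[(tert-butyldimethylsilyl)oxy]butan-2-ol F3 and converted with inversion (I2, PPh3, imidazole) into tert-butyl{[(3S)-3-iodobutyl]oxy}dimethylsilane F4.
- Iodine–lithium exchange with t-BuLi at −100 °C (retention) gives [(2S)-4-[(tert-butyldimethylsilyl)oxy]butan-2-yl]lithium F5, which is trapped at once with Me3SiCH2ZnBr·LiBr as [(2S)-4-[(tert-butyldimethylsilyl)oxy]butan-2-yl][(trimethylsilyl)methyl]zinc F6.
- Palladium-catalysed Negishi coupling of F6 with F1, with retention at both carbons, gives (5E)-5-[(2S)-4-[(tert-butyldimethylsilyl)oxy]-2-methylbutylidene]-3-methylfuran-2(5H)-one F7.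
- HF·pyridine liberates (5E)-5-[(2S)-4-hydroxy-2-methylbutylidene]-3-methylfuran-2(5H)-one F8, and Dess–Martin oxidation gives 6.

**Step 10.** Aqueous base may open the enol lactone, deprotonate H-2' or promote E→Z isomerisation of C5=C1', and protodeboronation of 7 may compete. Fallback with reversed polarity and no base, setting out from 6 and 18 and returning at 19:
- Takai iodo-olefination of 6 (CHI3, CrCl2) gives (5E)-5-[(2S,4E)-5-iodo-2-methylpent-4-en-1-ylidene]-3-methylfuran-2(5H)-one F9.
- 18 is converted with t-BuLi at −78 °C into {5-[5-(furan-3-ylmethyl)furan-3-yl]pent-2-en-2-yl}lithium F10 (metal trans to the CH2 chain) and with ZnBr2 into bromo{(2E)-5-[5-(furan-3-ylmethyl)furan-3-yl]pent-2-en-2-yl}zinc F11.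
- Negishi coupling of F11 with F9 (Pd(PPh3)4, THF, 25 °C) gives 19.

**Step 9.** Incomplete regiochemical equilibration of the alkenylzirconium would place the metal, and then iodine, on C7', and the regioisomeric iodides may be hard to separate. Fallback that fixes regiochemistry through a 1,1-dibromoalkene, setting out from 12 and 7 and returning at 19:
- Negishi coupling of 12 with commercial bromo[2-(1,3-dioxolan-2-yl)ethyl]zinc F12 gives 2-{2-[5-(furan-3-ylmethyl)furan-3-yl]ethyl}-1,3-dioxolane F13.
- Mild aqueous acid gives 3-[5-(furan-3-ylmethyl)furan-3-yl]propanal F14, and Ramirez olefination (CBr4, PPh3) gives 4-(4,4-dibromobut-3-en-1-yl)-2-(furan-3-ylmethyl)furan F15.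
- Suzuki–Miyaura coupling of F15 with 7 is trans-selective, so it replaces only the bromine trans to the chain and gives (5E)-5-[(2S,4E,6Z)-6-bromo-9-[5-(furan-3-ylmethyl)furan-3-yl]-2-methylnona-4,6-dien-1-ylidene]-3-methylfuran-2(5H)-one F16.
- Negishi methylation of F16 (MeZnCl, Pd(t-Bu3P)2) with retention gives 19.

**Step 6.** The doubly furyl-stabilised cation may be captured by a furan ring (oligomerisation), or the furans may be opened by the acid, before hydride transfer. Fallback that avoids both the cation and the acid, setting out from 9 and 15 and returning at 16: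
- Negishi coupling of 15 with 9 (the aldehyde is tolerated) gives 4-(pent-3-yn-1-yl)furan-2-carbaldehyde F17.
- NaBH4 gives [4-(pent-3-yn-1-yl)furan-2-yl]methanol F18, and methyl chloroformate/pyridine gives methyl [4-(pent-3-yn-1-yl)furan-2-yl]methyl carbonate F19.
- Palladium-catalysed benzylic-type Suzuki–Miyaura coupling of F19 with commercial furan-3-ylboronic acid F20 gives 16.

## Further compounds

F1 | step 3 | (5E)-5-(iodomethylidene)-3-methylfuran-2(5H)-one | CC1=C/C(=C\I)OC1=O  
F2 | step 3 | (3R)-butane-1,3-diol | O[C@H](C)CCO  
F3 | step 3 | (2R)-4-[(tert-butyldimethylsilyl)oxy]butan-2-ol | O[C@H](C)CCO[Si](C)(C)C(C)(C)C  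
F4 | step 3 | tert-butyl{[(3S)-3-iodobutyl]oxy}dimethylsilane | I[C@@H](C)CCO[Si](C)(C)C(C)(C)C  
F5 | step 3 | [(2S)-4-[(tert-butyldimethylsilyl)oxy]butan-2-yl]lithium | [Li][C@@H](C)CCO[Si](C)(C)C(C)(C)C  
F6 | step 3 | [(2S)-4-[(tert-butyldimethylsilyl)oxy]butan-2-yl][(trimethylsilyl)methyl]zinc | C[Si](C)(C)C[Zn][C@@H](C)CCO[Si](C)(C)C(C)(C)C  
F7 | step 3 | (5E)-5-[(2S)-4-[(tert-butyldimethylsilyl)oxy]-2-methylbutylidene]-3-methylfuran-2(5H)-one | CC1=C/C(=C\[C@@H](C)CCO[Si](C)(C)C(C)(C)C)OC1=O  
F8 | step 3 | (5E)-5-[(2S)-4-hydroxy-2-methylbutylidene]-3-methylfuran-2(5H)-one | CC1=C/C(=C\[C@@H](C)CCO)OC1=O  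
F9 | step 10 | (5E)-5-[(2S,4E)-5-iodo-2-methylpent-4-en-1-ylidene]-3-methylfuran-2(5H)-one | CC1=C/C(=C\[C@@H](C)C/C=C/I)OC1=O  
F10 | step 10 | {5-[5-(furan-3-ylmethyl)furan-3-yl]pent-2-en-2-yl}lithium (metal trans to the CH2 chain) | [Li]/C(C)=C/CCc1coc(Cc2ccoc2)c1  
F11 | step 10 | bromo{(2E)-5-[5-(furan-3-ylmethyl)furan-3-yl]pent-2-en-2-yl}zinc | Br[Zn]/C(C)=C/CCc1coc(Cc2ccoc2)c1  
F12 | step 9 | bromo[2-(1,3-dioxolan-2-yl)ethyl]zinc | Br[Zn]CCC1OCCO1  
F13 | step 9 | 2-{2-[5-(furan-3-ylmethyl)furan-3-yl]ethyl}-1,3-dioxolane | O1CCOC1CCc1coc(Cc2ccoc2)c1  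
F14 | step 9 | 3-[5-(furan-3-ylmethyl)furan-3-yl]propanal | O=CCCc1coc(Cc2ccoc2)c1  
F15 | step 9 | 4-(4,4-dibromobut-3-en-1-yl)-2-(furan-3-ylmethyl)furan | BrC(Br)=CCCc1coc(Cc2ccoc2)c1  
F16 | step 9 | (5E)-5-[(2S,4E,6Z)-6-bromo-9-[5-(furan-3-ylmethyl)furan-3-yl]-2-methylnona-4,6-dien-1-ylidene]-3-methylfuran-2(5H)-one | CC1=C/C(=C\[C@@H](C)C/C=C/C(Br)=C/CCc2coc(Cc3ccoc3)c2)OC1=O  
F17 | step 6 | 4-(pent-3-yn-1-yl)furan-2-carbaldehyde | CC#CCCc1coc(C=O)c1  
F18 | step 6 | [4-(pent-3-yn-1-yl)furan-2-yl]methanol | CC#CCCc1coc(CO)c1  
F19 | step 6 | methyl [4-(pent-3-yn-1-yl)furan-2-yl]methyl carbonate | CC#CCCc1coc(COC(=O)OC)c1  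
F20 | step 6 | furan-3-ylboronic acid | OB(O)c1ccoc1  
A1 | alternative 1 | (2Z)-3-iodo-2-methylprop-2-enoic acid | I/C=C(C)\C(O)=O  
A2 | alternative 1 | 2-(furan-3-ylmethyl)-4-[(3E,5E,8S)-4,8-dimethyldeca-3,5-dien-9-yn-1-yl]furan | C#C[C@@H](C)C/C=C/C(C)=C/CCc1coc(Cc2ccoc2)c1  
A3 | alternative 1 | (5Z)-5-[(2S,4E,6E)-9-[5-(furan-3-ylmethyl)furan-3-yl]-2,6-dimethylnona-4,6-dien-1-ylidene]-3-methylfuran-2(5H)-one | CC1=C/C(=C/[C@@H](C)C/C=C/C(C)=C/CCc2coc(Cc3ccoc3)c2)OC1=O  
A4 | alternative 2 | trimethyl[(3-methylfuran-2-yl)oxy]silane | Cc1ccoc1O[Si](C)(C)C  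
A5 | alternative 2 | (2S,4E,6E)-9-[5-(furan-3-ylmethyl)furan-3-yl]-2,6-dimethylnona-4,6-dienal | O=C[C@@H](C)C/C=C/C(C)=C/CCc1coc(Cc2ccoc2)c1  
A6 | alternative 2 | (5R)-5-[(1S,2S,4E,6E)-9-[5-(furan-3-ylmethyl)furan-3-yl]-1-hydroxy-2,6-dimethylnona-4,6-dien-1-yl]-3-methylfuran-2(5H)-one | O=C1O[C@H](C=C1C)[C@@H](O)[C@@H](C)C/C=C/C(C)=C/CCc1coc(Cc2ccoc2)c1  
A7 | alternative 3 | (5E)-5-(iodomethylidene)-3-methylfuran-2(5H)-one | CC1=C/C(=C\I)OC1=O  
A8 | alternative 3 | [(2S,4E,6E)-9-[5-(furan-3-ylmethyl)furan-3-yl]-6-methylnona-4,6-dien-2-yl][(trimethylsilyl)methyl]zinc | C[Si](C)(C)C[Zn][C@@H](C)C/C=C/C(C)=C/CCc1coc(Cc2ccoc2)c1  
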